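The earlier runs and the new flask are simulated for an exercise; the scatter is artificial.

The question was how far a racemate goes by 4.0 h and how unequal its two hands end up, in a dynamic kinetic resolution with a single-handed free catalyst.

| setting | violet | grey | flask |
|---|---|---|---|
| left-handed substrate | 10 mM | 10 mM | 10 mM |
| right-handed substrate | 10 mM | 10 mM | 10 mM |
| partner | 30 mM | 30 mM | 30.0 mM |
| free catalyst | 1.5 mM | 1.5 mM | 1.5 mM |
| racemization catalyst | 10 µM | 15 µM | 20 µM |
| impurity | 5.3 µM | 5.3 µM | 5.3 µM |
| remark | run made earlier | run made earlier |  |
| time |  |  | 4.0 h |

| run | time / h | left-handed substrate / % | right-handed substrate / % |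
|---|---|---|---|
| violet | 0.417 | 18.3 | 22.5 |
| violet | 0.833 | 11.6 | 12.6 |
| violet | 2.00 | 4.4 | 6.1 |
| violet | 5.00 | 1.9 | 1.4 |
| grey | 1.33 | 4.8 | 6.9 |
| grey | 2.50 | 4.7 | 0.8 |
| grey | 4.00 | 1.7 | 1.3 |
| grey | 5.00 | 0.2 | 0 |

(standard deviation of a reading: 1 percentage point)

- part of the left-handed substrate and right-handed substrate charged together that has reacted at 4.0 h
- excess of left-handed product over right-handed product in the product at 4.0 h
- excess of right-handed substrate over left-handed substrate among what is left of the two at 4.0 h

I followed one substrate molecule. At each moment it either reacts through free catalyst and partner or meets a working racemization catalyst and flips. I assumed that each impurity kills one racemization catalyst, so I reckoned with the live racemization catalyst, c(racemization catalyst) − c(impurity), here 14.7 µM and in violet 4.70 µM.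

With the other charges the same, as they are in violet and this flask, the flip odds should scale with that amount, so the leftover excess should scale inversely. Violet's first readings give eS of 10.3%, with 1 percentage point of scatter on each reading. Scaled to this flask, that is 3.29%. I took this as a rough bound from above, rough because of that scatter; violet's curves flatten afterwards, and a slower drain should leave a smaller difference. My bound from below was zero, towards which flips pull the two hands. For eP I drew no such bracket from the substrate readings.

The forecast put c at 97.3%, eS at 3%, just under my upper bound, and eP at 85%, arguing: “Grey runs only slightly faster than violet, which implies high selectivity”.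

The flask gave c 97.1%, eS 0.749%, inside the bracket, and eP 62.7%, which is 22 points below the forecast.

    racemization catalyst + impurity → spent catalyst B (k = 2.14 × 10⁵ /M/min)
    left-handed substrate + racemization catalyst ⇌ right-handed substrate + racemization catalyst, rate k2*[racemization catalyst]*[left-handed substrate] forward; the back reaction follows from the equilibrium constant (k = 18600 /M/min)
    partner + free catalyst + right-handed substrate → free catalyst + right-handed product (k = 504 /M²/min)
    partner + free catalyst + left-handed substrate → free catalyst + left-handed product (k = 2380 /M²/min)
    2 free catalyst → spent catalyst A (k = 3.69 /M/min)

The product excess already stood at 62.2% at 0.400 h. The live amount is 73.5% of the charge, and the flask keeps 73.5% of its racemization catalyst.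

With 0.021 mM of impurity, the reckoning for a neighbouring flask gives −1.00 µM, below zero, which I read as no live racemization catalyst, so flips should stop and the two hands should part. Computed, that neighbouring flask holds 0% racemization catalyst at 4.00 h, with 11.9% right-handed substrate left and 36.7% already gone to right-handed product, eS 98.8% and eP 16.6%.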